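If starting material leaves by several steps at once, the target's share of each portion consumed is a ratio of frequencies, and a curve of that ratio can be replaced by a mean.

    intermediate A → side product A (k1 = 0.021 h⁻¹)
    intermediate B → side product B (k2 = 0.0022 h⁻¹)
    starting material → target (k3 = 0.10 h⁻¹)
    starting material + protic impurity → quenched substrate (k4 = 2.8 L mol⁻¹ h⁻¹)
    intermediate B ⇌ intermediate C (K5 = 1.2, k5 = 0.033 h⁻¹)
    2 starting material → self-condensation product (k6 = 0.52 L mol⁻¹ h⁻¹)
    starting material → intermediate B (k7 = 0.030 h⁻¹)
    starting material ⇌ intermediate A (K8 = 2.3, k8 = 0.017 h⁻¹)

in all of them: protic impurity 0.190 M
- midnight: starting material 0.19 M; one stirred flow tank at steady state, fed with the mixture as stated, mean residence time 15 h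
- spring: starting material 0.19 M; everything together in a closed stirred flask, run for 15 h; time 15 h
- dusk: starting material 0.19 M (fed, over 7.50 h); all but starting material at the start; starting material goes in evenly over 7.50 h, the run ends at 15 h; time 15 h

- the set-up with the highest amount of target at the outlet or at the end, in percent of the starting material put in ("none" if the first two lie within 2 percentage points) (midnight / spring / dusk / none)
- amount of target at the outlet or at the end, in percent of the starting material put in, midnight
- amount of target at the outlet or at the end, in percent of the starting material put in, spring
- amount of target at the outlet or at the end, in percent of the starting material put in, dusk

- percentages count the starting material that a species holds: one self-condensation product counts as two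
- a doubled species enters its step squared and goes two at a time
- the stated concentrations are those of everything mixed, before any reaction; amounts are the same in each set-up
- the feed brings no volume worth counting
- run time (spring): 15 h

This hand reckoning is for spring, the closed flask. The steps to target, intermediate B and intermediate A take starting material at a summed frequency of 0.147 h⁻¹; the return from intermediate A is set aside. Self-condensation goes with c(starting material), whose mean over the conversion is 0.0950 M, so it adds 0.0988 h⁻¹. The quench by protic impurity is pseudo-first-order and, at the charge, runs at 0.532 h⁻¹. The target's share is then 12.9%, a first number to commit to.

The weak link is c(protic impurity), which falls from its charge as each quench spends one. At mid-conversion it has dropped by the quenched share of 0.0950 M. Passing that share back through the frequencies gives 68.4%, then 58.7%, then 60.5%. So the mid-conversion quench frequency is 0.371 h⁻¹ and the target's share there is 16.2%. But one mean point carries an error, since the share climbs from 11.4% at the start to 28.0% at full conversion, and the curve bends. Counting the middle 4 times against each end, over 6, gives the mean-curve share, the target's share averaged over conversion: 17.4%. The reckoning stops at spring.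

The forecast gives 20.2% for midnight, 17.4% for spring and 19.1% for dusk, with best none. Among its grounds: “the protic impurity takes a large share in all three set-ups”.

The simulation gives 20.2% for midnight, 17.3% for spring and 19.1% for dusk, with best none, so the forecast holds.

Spring ends at 17.3% against the mean-curve share of 17.4%. Without the quench, the spring run gives 39.9%, so the quench is the largest single effect on the spring yield, worth 23 percentage points. With protic impurity held at its charge, the spring run gives 13.0%, beside the first estimate of 12.9%, so the depletion of protic impurity is one part of the spring yield, worth 4.3 points.

In the neighbour, spring with 0.47 M of protic impurity, the same reckoning gives a quenched share of 81.6% and a mean-curve share of 7.58%. The simulation gives 7.58%.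

The numbers of this flask are those of an exercise; the flask was simulated.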